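**Plan**
1. Retrosynthesis: cut C16–C17 (methyl onto a 16-ketone), then C12–C13 (ring C, a C12 radical closing onto a spirocyclopentene that is latent ring D), then C4–C5 and C9–C10 in one operation (rings A and B), and last the two allyl arms on C8 and the C5–C6 bond.
2. Forward: the C3–C2–C1–C10(C20)=C5 unit from pent-4-yn-1-ol is joined to C6/C7 and C8/C9 by a rhodium-catalysed 1,4-addition; C8 is then made quaternary and spiro, the E-allylsilane and the Z-epoxy silyl ether are installed, rings A and B close together, ring C closes onto the cyclopentene (which becomes ring D), and C16, C3 and C19 are adjusted.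
3. Enabling feature (gibberellane numbering): ring A (C1–C5, C10) carries oxygen on C3 next to the quaternary C4 and is trans-fused through C5–C10 to the cyclopentane ring B (C5, C6, C8, C9, C10). This is the imprint of an epoxide-initiated cyclization that ends in a five-membered ring. C8 carries a symmetric cyclopentene, so it is not a stereocentre until ring C closes.
4. Stereochemistry: C6 from the (S)-BINAP–rhodium addition; C3 and C4 from Sharpless epoxidation of the Z-allylic alcohol; C5, C10 and C9 from the chair-like bicyclization; C3 is then inverted through the ketone; C8 and C13 from the cis closure of ring C; C16 from exo addition of the methyl nucleophile.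
5. Numbering: C7 is the CH2O carbon on C6, C18 (methyl) and C19 are on C4, C20 is the methyl on C10, C17 the methyl on C16; ring C = C8, C9, C11–C14; ring D = C8, C14, C13, C16, C15.

Key step: step 17

**Remarks**
- TBS = tert-butyldimethylsilyl; TBDPS = tert-butyldiphenylsilyl. α is the face of rings A/B that carries C20; β is the opposite face (H5, H9).
- "Spirohydrindane" (21–27) means the trans-fused ring A/B unit with 4β-CH3 (C18), 4α-CH2O (C19), 5β-H, 6α-H, 6β-CH2O (C7), 9β-H, 10α-CH3 (C20) and a cyclopent-3-ene spiro-fused at C8. In 28–36 ring C lies on the α face of ring B (C11 and C14 α, C15 β) and these descriptors are unchanged.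
- Assumption: 2-[(tert-butyldiphenylsilyl)oxy]acetaldehyde 6 is bought; it is otherwise made from ethylene glycol by monosilylation and oxidation.
- Assumption: the BINAP antipode in step 5 is assigned from the empirical facial rule for acyclic E-enoates (S ligand for the 3R ester). If the first run shows the opposite sense, the R ligand is used and nothing else changes.

**Step 1**
Reactants: 1 pent-4-yn-1-ol
Product: 3 (E)-5-iodo-4-methylpent-4-en-1-ol, via alkenylalane 2 (not isolated)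
Conditions: AlMe3 (3 equiv), Cp2ZrCl2 (0.25 equiv), CH2Cl2, 0 °C → rt; then I2, THF, −30 → 0 °C
Reagents that add atoms: trimethylaluminium, C[Al](C)C; iodine, II
Why: Negishi zirconium-catalysed carboalumination adds methyl and aluminium syn across the alkyne with aluminium on the terminal carbon, and iodinolysis with retention fixes the E geometry of the later C10=C5 alkene.

**Step 2**
Reactants: 3 (E)-5-iodo-4-methylpent-4-en-1-ol
Product: 4 TBS ether of 3
Conditions: TBSCl, imidazole, DMF, rt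
Reagents that add atoms: tert-butyldimethylsilyl chloride, CC(C)(C)[Si](C)(C)Cl
Why: Routine silylation of a primary alcohol, needed before the enolate chemistry of step 6.

**Step 3**
Reactants: 4 TBS ether of 3
Product: 5 (E)-alkenyl pinacol boronate
Conditions: B2pin2, PdCl2(PPh3)2 (3 mol%), PPh3, KOPh, toluene, 50 °C
Reagents that add atoms: bis(pinacolato)diboron, CC1(C)OB(OC1(C)C)B1OC(C)(C)C(C)(C)O1
Why: Miyaura borylation of an alkenyl iodide proceeds with retention of the alkene geometry.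

**Step 4**
Reactants: 6 2-[(tert-butyldiphenylsilyl)oxy]acetaldehyde
Product: 7 methyl (E)-4-[(tert-butyldiphenylsilyl)oxy]but-2-enoate
Conditions: Ph3P=CHCO2Me, CH2Cl2, rt
Reagents that add atoms: methyl (triphenylphosphoranylidene)acetate, COC(=O)C=P(c1ccccc1)(c1ccccc1)c1ccccc1
Why: Wittig olefination with a stabilised ylide is expected to give the E-enoate.

**Step 5**
Reactants: 5 (E)-alkenyl pinacol boronate; 7 methyl (E)-4-[(tert-butyldiphenylsilyl)oxy]but-2-enoate
Product: 8 methyl (3R,4E)-8-(TBS-oxy)-3-[(TBDPS-oxy)methyl]-5-methyloct-4-enoate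
Conditions: [RhCl(C2H4)2]2 (2.5 mol%), (S)-BINAP (6 mol%), KOH (0.3 equiv), dioxane/H2O 10:1, 60 °C
Reagents that add atoms: none
Why: Hayashi–Miyaura rhodium-catalysed asymmetric 1,4-addition forms the C5–C6 bond with the alkene geometry intact, and the BINAP-bound alkenylrhodium species selects one face of the E-enoate to set C6 (3R in 8).

**Step 6**
Reactants: 8 methyl (3R,4E)-8-(TBS-oxy)-3-[(TBDPS-oxy)methyl]-5-methyloct-4-enoate
Product: 10 methyl (3S,4E)-2,2-diallyl-8-(TBS-oxy)-3-[(TBDPS-oxy)methyl]-5-methyloct-4-enoate, via monoallyl ester 9 (not isolated)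
Conditions: LDA (1.1 equiv), THF, −78 °C, allyl bromide; then LDA (1.3 equiv), DMPU, −78 → −20 °C, allyl bromide
Reagents that add atoms: allyl bromide, C=CCBr
Why: Two successive ester enolate alkylations with a reactive allylic halide build the quaternary C8, which is not stereogenic because both new groups are alike.

**Step 7**
Reactants: 10 diallyl ester
Product: 11 methyl 1-[(2S,3E)-7-(TBS-oxy)-1-(TBDPS-oxy)-4-methylhept-3-en-2-yl]cyclopent-3-ene-1-carboxylate
Conditions: first-generation Grubbs catalyst RuCl2(=CHPh)(PCy3)2 (3 mol%), CH2Cl2, 40 °C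
Reagents that add atoms: none
Why: Ring-closing metathesis of the 1,6-diene gives the cyclopentene, and the first-generation catalyst leaves the trisubstituted C5=C10 alkene untouched.

**Step 8**
Reactants: 11 spirocyclopentene ester
Product: 12 cyclopent-3-ene-1-carbaldehyde (C9 aldehyde)
Conditions: DIBAL-H (1.1 equiv), toluene, −78 °C; MeOH, Rochelle salt
Reagents that add atoms: none
Why: Partial DIBAL-H reduction of an ester on a quaternary carbon should stop at the aldehyde because the hindered aluminium hemiacetal survives until the cold quench.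

**Step 9**
Reactants: 12 C9 aldehyde
Product: 13 (E)-2-iodoethenyl compound
Conditions: CHI3 (2 equiv), CrCl2 (6 equiv), THF/dioxane, 0 °C → rt
Reagents that add atoms: iodoform, IC(I)I
Why: Takai iodoolefination converts a hindered, non-enolisable aldehyde into the E-alkenyl iodide (C9=C11).

**Step 10**
Reactants: 13 (E)-alkenyl iodide
Product: 14 (E)-allylsilane
Conditions: Me3SiCH2MgCl (2 equiv), Pd(PPh3)4 (5 mol%), THF, rt
Reagents that add atoms: (trimethylsilyl)methylmagnesium chloride, C[Si](C)(C)C[Mg]Cl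
Why: Kumada coupling of an alkenyl iodide under zerovalent palladium retains the E geometry and installs C12 with its silicon.

**Step 11**
Reactants: 14 (E)-allylsilane
Product: 15 primary alcohol (C3–OH)
Conditions: PPTS (0.3 equiv), MeOH, rt
Reagents that add atoms: none
Why: Mild acid-catalysed methanolysis removes the primary TBS ether, while the TBDPS ether and the allylsilane tolerate the weak acid.

**Step 12**
Reactants: 15 primary alcohol
Product: 16 aldehyde (C3)
Conditions: DMP, pyridine, CH2Cl2, 0 °C → rt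
Reagents that add atoms: none
Why: Dess–Martin oxidation gives the aldehyde without acid strong enough to harm the allylsilane.

**Step 13**
Reactants: 16 aldehyde
Product: 17 ethyl (2Z,6E,8S)-enoate
Conditions: (CF3CH2O)2P(O)CH(CH3)CO2Et, KHMDS, 18-crown-6, THF, −78 °C
Reagents that add atoms: ethyl 2-[bis(2,2,2-trifluoroethoxy)phosphoryl]propanoate, CCOC(=O)C(C)P(=O)(OCC(F)(F)F)OCC(F)(F)F
Why: Still–Gennari olefination is kinetically Z-selective and places the ester carbon (C19) cis to the chain on the new C3=C4 alkene.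

**Step 14**
Reactants: 17 Z-enoate
Product: 18 (2Z,6E,8S)-allylic alcohol
Conditions: DIBAL-H (2.5 equiv), CH2Cl2, −78 °C
Reagents that add atoms: none
Why: DIBAL-H 1,2-reduction of an enoate gives the allylic alcohol without touching the alkene geometry.

**Step 15**
Reactants: 18 Z-allylic alcohol
Product: 19 (2S,3R)-epoxy alcohol
Conditions: Ti(OiPr)4 (0.2 equiv), L-(+)-DET (0.25 equiv), t-BuOOH, 4 Å MS, CH2Cl2, −20 °C
Reagents that add atoms: tert-butyl hydroperoxide, CC(C)(C)OO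
Why: Sharpless asymmetric epoxidation is directed by the allylic hydroxyl, so only the C3=C4 alkene reacts, and the L-(+)-tartrate complex delivers oxygen to the face that gives C4 S and C3 R.

**Step 16**
Reactants: 19 epoxy alcohol
Product: 20 epoxy TBS ether (cyclization precursor)
Conditions: TBSCl, imidazole, CH2Cl2, 0 °C → rt
Reagents that add atoms: tert-butyldimethylsilyl chloride, CC(C)(C)[Si](C)(C)Cl
Why: Routine silylation masks C19–OH so that it cannot open the epoxide or bind the Lewis acid.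

**Step 17**
Reactants: 20 epoxy TBS ether
Product: 21 9α-vinyl-19-(TBS-oxy)-7-(TBDPS-oxy)spirohydrindan-3α-ol
Conditions: MeAlCl2 (2 equiv), CH2Cl2, −90 → −78 °C; Et3N, MeOH/H2O
Reagents that add atoms: none
Why: MeAlCl2 binds the epoxide oxygen, C5 of the E-C5=C10 alkene attacks the tertiary C4 anti to the departing oxygen, C9 of the allylsilane takes the emerging C10 cation, and the β-silyl cation at C11 loses Me3Si to leave the C9 vinyl group; the closest known type is the Lewis-acid, epoxide-initiated cationic polyene cyclization terminated by an allylsilane to give a trans-fused vinylcyclopentane. Ring A closes 6-endo through a chair and ring B closes 5-exo onto the allylsilane. C4 is set by inversion at the epoxide carbon (the Z-derived CH2OTBS arm ends axial, C18 equatorial) and C3 keeps its epoxide configuration, so the hydroxyl emerges equatorial (3α). C5 and C10 follow from anti addition across the E alkene in the chair (H5 and C20 trans), and C9 from the pseudo-equatorial placement of the reacting alkene in the closing five-membered ring, which puts the vinyl group cis to C20. The step needs opening at C4 only, full bicyclization instead of proton loss or capture by the C7 ether oxygen or the cyclopentene, and one face at C9. The tertiary C4, the nucleophilic allylsilane, the poorly basic TBDPS ether and the matched C6 centre (allylic strain holds the quaternary C8 on the face opposite to the incoming C4) are expected to secure these.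

**Step 18**
Reactants: 21 spirohydrindan-3α-ol
Product: 22 spirohydrindan-3-one
Conditions: DMP, pyridine, CH2Cl2, 0 °C → rt
Reagents that add atoms: none
Why: Dess–Martin oxidation of the secondary alcohol removes the C3 configuration that the epoxide opening set.

**Step 19**
Reactants: 22 spirohydrindan-3-one
Product: 23 spirohydrindan-3β-ol
Conditions: LiBH(s-Bu)3, THF, −78 °C; NaOH, H2O2, 0 °C
Reagents that add atoms: none
Why: L-Selectride reduction delivers hydride along the equatorial direction, as with 4,4-disubstituted 3-ketones of terpenoids, and should give the axial 3β alcohol.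

**Step 20**
Reactants: 23 spirohydrindan-3β-ol
Product: 24 3β,19-bis(TBS-oxy)-7-(TBDPS-oxy)-9α-vinylspirohydrindane
Conditions: TBSOTf, 2,6-lutidine, CH2Cl2, 0 °C → rt
Reagents that add atoms: tert-butyldimethylsilyl trifluoromethanesulfonate, CC(C)(C)[Si](C)(C)OS(=O)(=O)C(F)(F)F
Why: Silylation with the silyl triflate protects the hindered axial alcohol against the oxidations of steps 25 and 28.

**Step 21**
Reactants: 24 9α-vinylspirohydrindane
Product: 26 9α-(2-hydroxyethyl)spirohydrindane, via borane 25 (not isolated)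
Conditions: 9-BBN (1.3 equiv), THF, 0 °C → rt; NaOH, H2O2
Reagents that add atoms: hydrogen peroxide, OO (oxygen on C12); 9-borabicyclo[3.3.1]nonane, B1C2CCCC1CCC2 (boron in 25 only)
Why: Brown hydroboration–oxidation with 9-BBN engages the monosubstituted alkene much faster than the cyclopentene and places oxygen on the terminal carbon C12.

**Step 22**
Reactants: 26 9α-(2-hydroxyethyl)spirohydrindane
Product: 27 9α-(2-iodoethyl)spirohydrindane
Conditions: I2, PPh3, imidazole, CH2Cl2, 0 °C → rt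
Reagents that add atoms: iodine, II
Why: Appel-type iodination converts the primary alcohol into the radical precursor.

**Step 23**
Reactants: 27 9α-(2-iodoethyl)spirohydrindane
Product: 28 3β,19-bis(TBS-oxy)-7-(TBDPS-oxy)-17-norgibberell-15-ene
Conditions: Co(dmgH)2(py)(SnPh3) (15 mol%), i-Pr2NEt, MeCN, blue LEDs, rt
Reagents that add atoms: none
Why: In this cobaloxime-catalysed radical Heck-type cyclization of an alkyl iodide, the C12 radical adds 6-exo to the alkene carbon on its own (α) side (C13), which sets C8 and C13 in the cis-fused bicyclo[3.2.1]octane, and hydrogen is then lost from C15, the only position Bredt's rule allows, to leave the C15=C16 alkene.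

**Step 24**
Reactants: 28 17-norgibberell-15-ene
Product: 30 3β,19-bis(TBS-oxy)-7-(TBDPS-oxy)-17-norgibberellan-16-exo-ol, via borane 29 (not isolated)
Conditions: 9-BBN (3 equiv), THF, 65 °C; NaOH, H2O2, 0 °C → rt
Reagents that add atoms: hydrogen peroxide, OO (oxygen on C16); 9-borabicyclo[3.3.1]nonane, B1C2CCCC1CCC2 (boron in 29 only)
Why: Hydroboration–oxidation with the bulky borane from the exo face should place boron, then hydroxyl, on C16, the alkene carbon remote from the quaternary C8 and its neighbouring CH2OTBDPS arm; the C16 configuration is lost in step 25.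

**Step 25**
Reactants: 30 17-norgibberellan-16-exo-ol
Product: 31 17-norgibberellan-16-one
Conditions: DMP, pyridine, CH2Cl2, rt
Reagents that add atoms: none
Why: Dess–Martin oxidation gives the ketone while all other oxygens are silylated.

**Step 26**
Reactants: 31 17-norgibberellan-16-one
Product: 32 3β,19-bis(TBS-oxy)-7-(TBDPS-oxy)gibberellan-16-ol (16-CH3 exo, 16-OH endo)
Conditions: MeMgBr, CeCl3, THF, −78 °C
Reagents that add atoms: methylmagnesium bromide, C[Mg]Br
Why: Cerium-mediated Grignard addition suppresses enolisation, and attack on the bicyclo[3.2.1]octan-6-one from the open exo face sets C16 with methyl exo and hydroxyl endo (towards C11/C12).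

**Step 27**
Reactants: 32 tris-silylated gibberellan-16-ol
Product: 33 gibberellane-16,19-diol 3-TBS 7-TBDPS ether
Conditions: HF·pyridine, pyridine, THF, 0 °C → rt
Reagents that add atoms: none
Why: Buffered fluoride desilylation cleaves the primary TBS ether before the hindered secondary TBS ether and the TBDPS ether.

**Step 28**
Reactants: 33 16,19-diol
Product: 35 3β-(TBS-oxy)-7-(TBDPS-oxy)-16-hydroxygibberellan-19-oic acid, via aldehyde 34 (not isolated)
Conditions: TEMPO (cat.), NaOCl (cat.), NaClO2, MeCN/phosphate buffer pH 6.7, 35 °C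
Reagents that add atoms: sodium chlorite, [Na+].[O-]Cl=O
Why: Nitroxyl/hypochlorite oxidation of the primary alcohol followed in the same flask by Pinnick-type chlorite oxidation gives the acid, and the tertiary alcohol cannot be oxidised.

**Step 29**
Reactants: 35 silylated acid
Product: 36 3β,7,16-trihydroxygibberellan-19-oic acid (CNP0170663.1)
Conditions: TBAF, THF, 50 °C; aq. citric acid
Reagents that add atoms: none
Why: Fluoride-mediated global desilylation frees the 3β and C7 hydroxyls without acid that could ionise the tertiary C16 alcohol.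

**Compound list**
1 | pent-4-yn-1-ol | C#CCCCO | starting material
2 | (E)-[5-(dimethylalumanyloxy)-2-methylpent-1-en-1-yl]dimethylalumane (alkenylalane) | C[Al](C)OCCC/C(C)=C/[Al](C)C | intermediate
3 | (E)-5-iodo-4-methylpent-4-en-1-ol | OCCC/C(C)=C/I | intermediate
4 | tert-butyl{[(E)-5-iodo-4-methylpent-4-en-1-yl]oxy}dimethylsilane | CC(C)(C)[Si](C)(C)OCCC/C(C)=C/I | intermediate
5 | tert-butyldimethyl{[(E)-4-methyl-5-(4,4,5,5-tetramethyl-1,3,2-dioxaborolan-2-yl)pent-4-en-1-yl]oxy}silane | CC(C)(C)[Si](C)(C)OCCC/C(C)=C/B1OC(C)(C)C(C)(C)O1 | intermediate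
6 | 2-[(tert-butyldiphenylsilyl)oxy]acetaldehyde | O=CCO[Si](c1ccccc1)(c1ccccc1)C(C)(C)C | starting material
7 | methyl (E)-4-[(tert-butyldiphenylsilyl)oxy]but-2-enoate | COC(=O)/C=C/CO[Si](c1ccccc1)(c1ccccc1)C(C)(C)C | intermediate
8 | methyl (3R,4E)-8-[(tert-butyldimethylsilyl)oxy]-3-{[(tert-butyldiphenylsilyl)oxy]methyl}-5-methyloct-4-enoate | CC(C)(C)[Si](C)(C)OCCC/C(C)=C/[C@H](CO[Si](c1ccccc1)(c1ccccc1)C(C)(C)C)CC(=O)OC | intermediate
9 | methyl (3S,4E)-2-allyl-8-[(tert-butyldimethylsilyl)oxy]-3-{[(tert-butyldiphenylsilyl)oxy]methyl}-5-methyloct-4-enoate, C2 epimers (monoallyl ester) | CC(C)(C)[Si](C)(C)OCCC/C(C)=C/[C@H](CO[Si](c1ccccc1)(c1ccccc1)C(C)(C)C)C(CC=C)C(=O)OC | intermediate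
10 | methyl (3S,4E)-2,2-diallyl-8-[(tert-butyldimethylsilyl)oxy]-3-{[(tert-butyldiphenylsilyl)oxy]methyl}-5-methyloct-4-enoate | CC(C)(C)[Si](C)(C)OCCC/C(C)=C/[C@H](CO[Si](c1ccccc1)(c1ccccc1)C(C)(C)C)C(CC=C)(CC=C)C(=O)OC | intermediate
11 | methyl 1-[(2S,3E)-7-[(tert-butyldimethylsilyl)oxy]-1-[(tert-butyldiphenylsilyl)oxy]-4-methylhept-3-en-2-yl]cyclopent-3-ene-1-carboxylate | CC(C)(C)[Si](C)(C)OCCC/C(C)=C/[C@H](CO[Si](c1ccccc1)(c1ccccc1)C(C)(C)C)C1(CC=CC1)C(=O)OC | intermediate
12 | 1-[(2S,3E)-7-[(tert-butyldimethylsilyl)oxy]-1-[(tert-butyldiphenylsilyl)oxy]-4-methylhept-3-en-2-yl]cyclopent-3-ene-1-carbaldehyde | CC(C)(C)[Si](C)(C)OCCC/C(C)=C/[C@H](CO[Si](c1ccccc1)(c1ccccc1)C(C)(C)C)C1(CC=CC1)C=O | intermediate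
13 | tert-butyl{[(4E,6S)-7-[(tert-butyldiphenylsilyl)oxy]-6-{1-[(E)-2-iodoethenyl]cyclopent-3-en-1-yl}-4-methylhept-4-en-1-yl]oxy}dimethylsilane | CC(C)(C)[Si](C)(C)OCCC/C(C)=C/[C@H](CO[Si](c1ccccc1)(c1ccccc1)C(C)(C)C)C1(CC=CC1)/C=C/I | intermediate
14 | tert-butyl{[(4E,6S)-7-[(tert-butyldiphenylsilyl)oxy]-4-methyl-6-{1-[(E)-3-(trimethylsilyl)prop-1-en-1-yl]cyclopent-3-en-1-yl}hept-4-en-1-yl]oxy}dimethylsilane | CC(C)(C)[Si](C)(C)OCCC/C(C)=C/[C@H](CO[Si](c1ccccc1)(c1ccccc1)C(C)(C)C)C1(CC=CC1)/C=C/C[Si](C)(C)C | intermediate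
15 | (4E,6S)-7-[(tert-butyldiphenylsilyl)oxy]-4-methyl-6-{1-[(E)-3-(trimethylsilyl)prop-1-en-1-yl]cyclopent-3-en-1-yl}hept-4-en-1-ol | OCCC/C(C)=C/[C@H](CO[Si](c1ccccc1)(c1ccccc1)C(C)(C)C)C1(CC=CC1)/C=C/C[Si](C)(C)C | intermediate
16 | (4E,6S)-7-[(tert-butyldiphenylsilyl)oxy]-4-methyl-6-{1-[(E)-3-(trimethylsilyl)prop-1-en-1-yl]cyclopent-3-en-1-yl}hept-4-enal | O=CCC/C(C)=C/[C@H](CO[Si](c1ccccc1)(c1ccccc1)C(C)(C)C)C1(CC=CC1)/C=C/C[Si](C)(C)C | intermediate
17 | ethyl (2Z,6E,8S)-9-[(tert-butyldiphenylsilyl)oxy]-2,6-dimethyl-8-{1-[(E)-3-(trimethylsilyl)prop-1-en-1-yl]cyclopent-3-en-1-yl}nona-2,6-dienoate | CCOC(=O)/C(C)=C\CC/C(C)=C/[C@H](CO[Si](c1ccccc1)(c1ccccc1)C(C)(C)C)C1(CC=CC1)/C=C/C[Si](C)(C)C | intermediate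
18 | (2Z,6E,8S)-9-[(tert-butyldiphenylsilyl)oxy]-2,6-dimethyl-8-{1-[(E)-3-(trimethylsilyl)prop-1-en-1-yl]cyclopent-3-en-1-yl}nona-2,6-dien-1-ol | OC/C(C)=C\CC/C(C)=C/[C@H](CO[Si](c1ccccc1)(c1ccccc1)C(C)(C)C)C1(CC=CC1)/C=C/C[Si](C)(C)C | intermediate
19 | {(2S,3R)-3-[(3E,5S)-6-[(tert-butyldiphenylsilyl)oxy]-3-methyl-5-{1-[(E)-3-(trimethylsilyl)prop-1-en-1-yl]cyclopent-3-en-1-yl}hex-3-en-1-yl]-2-methyloxiran-2-yl}methanol | OC[C@]1(C)O[C@@H]1CC/C(C)=C/[C@H](CO[Si](c1ccccc1)(c1ccccc1)C(C)(C)C)C1(CC=CC1)/C=C/C[Si](C)(C)C | intermediate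
20 | tert-butyl({(2S,3R)-3-[(3E,5S)-6-[(tert-butyldiphenylsilyl)oxy]-3-methyl-5-{1-[(E)-3-(trimethylsilyl)prop-1-en-1-yl]cyclopent-3-en-1-yl}hex-3-en-1-yl]-2-methyloxiran-2-yl}methoxy)dimethylsilane | CC(C)(C)[Si](C)(C)OC[C@]1(C)O[C@@H]1CC/C(C)=C/[C@H](CO[Si](c1ccccc1)(c1ccccc1)C(C)(C)C)C1(CC=CC1)/C=C/C[Si](C)(C)C | intermediate
21 | 9α-vinyl-19-(TBS-oxy)-7-(TBDPS-oxy)spirohydrindan-3α-ol (3-OH equatorial) | C[C@@]12CC[C@@H](O)[C@@](C)(CO[Si](C)(C)C(C)(C)C)[C@H]1[C@H](CO[Si](c3ccccc3)(c3ccccc3)C(C)(C)C)C1(CC=CC1)[C@H]2C=C | intermediate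
22 | 9α-vinyl-19-(TBS-oxy)-7-(TBDPS-oxy)spirohydrindan-3-one | C[C@@]12CCC(=O)[C@@](C)(CO[Si](C)(C)C(C)(C)C)[C@H]1[C@H](CO[Si](c3ccccc3)(c3ccccc3)C(C)(C)C)C1(CC=CC1)[C@H]2C=C | intermediate
23 | 9α-vinyl-19-(TBS-oxy)-7-(TBDPS-oxy)spirohydrindan-3β-ol (3-OH axial) | C[C@@]12CC[C@H](O)[C@@](C)(CO[Si](C)(C)C(C)(C)C)[C@H]1[C@H](CO[Si](c3ccccc3)(c3ccccc3)C(C)(C)C)C1(CC=CC1)[C@H]2C=C | intermediate
24 | 3β,19-bis(TBS-oxy)-7-(TBDPS-oxy)-9α-vinylspirohydrindane | C[C@@]12CC[C@H](O[Si](C)(C)C(C)(C)C)[C@@](C)(CO[Si](C)(C)C(C)(C)C)[C@H]1[C@H](CO[Si](c3ccccc3)(c3ccccc3)C(C)(C)C)C1(CC=CC1)[C@H]2C=C | intermediate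
25 | 9α-[2-(9-borabicyclo[3.3.1]nonan-9-yl)ethyl] analogue of 24 (borane) | C[C@@]12CC[C@H](O[Si](C)(C)C(C)(C)C)[C@@](C)(CO[Si](C)(C)C(C)(C)C)[C@H]1[C@H](CO[Si](c3ccccc3)(c3ccccc3)C(C)(C)C)C1(CC=CC1)[C@H]2CCB1C2CCCC1CCC2 | intermediate
26 | 3β,19-bis(TBS-oxy)-7-(TBDPS-oxy)-9α-(2-hydroxyethyl)spirohydrindane | C[C@@]12CC[C@H](O[Si](C)(C)C(C)(C)C)[C@@](C)(CO[Si](C)(C)C(C)(C)C)[C@H]1[C@H](CO[Si](c3ccccc3)(c3ccccc3)C(C)(C)C)C1(CC=CC1)[C@H]2CCO | intermediate
27 | 3β,19-bis(TBS-oxy)-7-(TBDPS-oxy)-9α-(2-iodoethyl)spirohydrindane | C[C@@]12CC[C@H](O[Si](C)(C)C(C)(C)C)[C@@](C)(CO[Si](C)(C)C(C)(C)C)[C@H]1[C@H](CO[Si](c3ccccc3)(c3ccccc3)C(C)(C)C)C1(CC=CC1)[C@H]2CCI | intermediate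
28 | 3β,19-bis(TBS-oxy)-7-(TBDPS-oxy)-17-norgibberell-15-ene | C[C@@]12CC[C@H](O[Si](C)(C)C(C)(C)C)[C@@](C)(CO[Si](C)(C)C(C)(C)C)[C@H]1[C@H](CO[Si](c4ccccc4)(c4ccccc4)C(C)(C)C)[C@@]13C[C@@H](CC[C@@H]21)C=C3 | intermediate
29 | 16-exo-(9-borabicyclo[3.3.1]nonan-9-yl)-3β,19-bis(TBS-oxy)-7-(TBDPS-oxy)-17-norgibberellane (borane) | C[C@@]12CC[C@H](O[Si](C)(C)C(C)(C)C)[C@@](C)(CO[Si](C)(C)C(C)(C)C)[C@H]1[C@H](CO[Si](c4ccccc4)(c4ccccc4)C(C)(C)C)[C@@]13C[C@@H](CC[C@@H]21)[C@H](B1C2CCCC1CCC2)C3 | intermediate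
30 | 3β,19-bis(TBS-oxy)-7-(TBDPS-oxy)-17-norgibberellan-16-exo-ol | C[C@@]12CC[C@H](O[Si](C)(C)C(C)(C)C)[C@@](C)(CO[Si](C)(C)C(C)(C)C)[C@H]1[C@H](CO[Si](c4ccccc4)(c4ccccc4)C(C)(C)C)[C@@]13C[C@@H](CC[C@@H]21)[C@H](O)C3 | intermediate
31 | 3β,19-bis(TBS-oxy)-7-(TBDPS-oxy)-17-norgibberellan-16-one | C[C@@]12CC[C@H](O[Si](C)(C)C(C)(C)C)[C@@](C)(CO[Si](C)(C)C(C)(C)C)[C@H]1[C@H](CO[Si](c4ccccc4)(c4ccccc4)C(C)(C)C)[C@@]13C[C@@H](CC[C@@H]21)C(=O)C3 | intermediate
32 | 3β,19-bis(TBS-oxy)-7-(TBDPS-oxy)gibberellan-16-ol (16-CH3 exo, 16-OH endo) | C[C@@]12CC[C@H](O[Si](C)(C)C(C)(C)C)[C@@](C)(CO[Si](C)(C)C(C)(C)C)[C@H]1[C@H](CO[Si](c4ccccc4)(c4ccccc4)C(C)(C)C)[C@@]13C[C@@H](CC[C@@H]21)[C@@](C)(O)C3 | intermediate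
33 | 3β-(TBS-oxy)-7-(TBDPS-oxy)gibberellane-16,19-diol | C[C@@]12CC[C@H](O[Si](C)(C)C(C)(C)C)[C@@](C)(CO)[C@H]1[C@H](CO[Si](c4ccccc4)(c4ccccc4)C(C)(C)C)[C@@]13C[C@@H](CC[C@@H]21)[C@@](C)(O)C3 | intermediate
34 | 3β-(TBS-oxy)-7-(TBDPS-oxy)-16-hydroxygibberellan-19-al (aldehyde) | C[C@@]12CC[C@H](O[Si](C)(C)C(C)(C)C)[C@@](C)(C=O)[C@H]1[C@H](CO[Si](c4ccccc4)(c4ccccc4)C(C)(C)C)[C@@]13C[C@@H](CC[C@@H]21)[C@@](C)(O)C3 | intermediate
35 | 3β-(TBS-oxy)-7-(TBDPS-oxy)-16-hydroxygibberellan-19-oic acid | C[C@@]12CC[C@H](O[Si](C)(C)C(C)(C)C)[C@@](C)(C(=O)O)[C@H]1[C@H](CO[Si](c4ccccc4)(c4ccccc4)C(C)(C)C)[C@@]13C[C@@H](CC[C@@H]21)[C@@](C)(O)C3 | intermediate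
36 | 3β,7,16-trihydroxygibberellan-19-oic acid (5β-H, 9β-H, 10α-CH3, 4α-CO2H, 16-CH3 exo), CNP0170663.1 | C[C@@]12CC[C@H](O)[C@@](C)(C(=O)O)[C@H]1[C@H](CO)[C@@]13C[C@@H](CC[C@@H]21)[C@@](C)(O)C3 | target

**Step count and risks**
Total step count: 29. Longest linear sequence: 28 steps (steps 1–3 and 5–29, from 1 to 36); step 4 is a one-step side branch.

The three steps most likely to fail:

Step 17. The C10 cation may be quenched before ring B closes (proton loss, capture by the C7 ether oxygen or by the cyclopentene), or the allylsilane may add with poor facial control at C9. The fallback replaces the cationic closure by an oxidative radical bicyclization steered by the C6 centre alone. It sets out from 16 and comes back at 24. Aldehyde 16 is added to the lithium enolate of ethyl propanoate to give the β-hydroxy ester F1, which Dess–Martin oxidation turns into the β-keto ester F2. Mn(OAc)3·2H2O with Cu(OAc)2 in AcOH generates the C4 radical, which closes ring A 6-endo and ring B 5-exo. Divalent copper oxidises the resulting β-silyl radical, and loss of silicon leaves the vinyl group in the bicyclic keto ester F3 (ester axial, C5/C10/C9 set by allylic strain at C6). LiBH(s-Bu)3 gives the 3β-hydroxy ester F4, LiAlH4 the 3β,19-diol F5, and excess TBSOTf/2,6-lutidine silylates both hydroxyls to give 24.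

Step 23. The C12 radical may abstract the allylic C14 hydrogen (1,5-transfer), the primary alkylcobalt may lose hydrogen back to the vinyl compound, or addition may occur at the wrong alkene carbon. The fallback closes ring C by a polar carbonyl–ene reaction. It sets out from 26 and comes back at 28. Dess–Martin oxidation of 26 gives the C12 aldehyde F6. Me2AlCl in CH2Cl2 at −78 °C promotes the intramolecular ene reaction (C12–C13 bond, hydrogen transferred from C15), giving the 12-hydroxy-15-ene F7. NaH, CS2 and MeI convert it into the xanthate F8, and Barton–McCombie deoxygenation with concentrated Bu3SnH/AIBN (to outrun homoallyl rearrangement) gives 28.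

Step 24. Boron delivery may not discriminate well enough between C15 and C16, or the hindered alkene may react sluggishly. The fallback lets the ring-closing radical itself mark C16, so no regiochemical choice on the alkene is needed. It sets out from 27 and comes back at 30. Iodine atom-transfer cyclization of 27 ((Bu3Sn)2 cat., hν, benzene) gives the 16-iodide F9. Radical hydroxylation (Bu3SnH under dry air, then PPh3) replaces iodine by hydroxyl to give 30 as a C16 epimer mixture, which is of no consequence before step 25.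

**Further compounds**
F1 | step 17 | ethyl (6E,8S)-9-[(tert-butyldiphenylsilyl)oxy]-3-hydroxy-2,6-dimethyl-8-{1-[(E)-3-(trimethylsilyl)prop-1-en-1-yl]cyclopent-3-en-1-yl}non-6-enoate (C2/C3 mixture) | CCOC(=O)C(C)C(O)CC/C(C)=C/[C@H](CO[Si](c1ccccc1)(c1ccccc1)C(C)(C)C)C1(CC=CC1)/C=C/C[Si](C)(C)C
F2 | step 17 | ethyl (6E,8S)-9-[(tert-butyldiphenylsilyl)oxy]-2,6-dimethyl-3-oxo-8-{1-[(E)-3-(trimethylsilyl)prop-1-en-1-yl]cyclopent-3-en-1-yl}non-6-enoate | CCOC(=O)C(C)C(=O)CC/C(C)=C/[C@H](CO[Si](c1ccccc1)(c1ccccc1)C(C)(C)C)C1(CC=CC1)/C=C/C[Si](C)(C)C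
F3 | step 17 | ethyl 3-oxo-7-(TBDPS-oxy)-9α-vinylspirohydrindan-19-oate (4α ester axial) | C[C@@]12CCC(=O)[C@@](C)(C(=O)OCC)[C@H]1[C@H](CO[Si](c3ccccc3)(c3ccccc3)C(C)(C)C)C1(CC=CC1)[C@H]2C=C
F4 | step 17 | ethyl 3β-hydroxy-7-(TBDPS-oxy)-9α-vinylspirohydrindan-19-oate | C[C@@]12CC[C@H](O)[C@@](C)(C(=O)OCC)[C@H]1[C@H](CO[Si](c3ccccc3)(c3ccccc3)C(C)(C)C)C1(CC=CC1)[C@H]2C=C
F5 | step 17 | 7-(TBDPS-oxy)-9α-vinylspirohydrindane-3β,19-diol | C[C@@]12CC[C@H](O)[C@@](C)(CO)[C@H]1[C@H](CO[Si](c3ccccc3)(c3ccccc3)C(C)(C)C)C1(CC=CC1)[C@H]2C=C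
F6 | step 23 | 3β,19-bis(TBS-oxy)-7-(TBDPS-oxy)-9α-(2-oxoethyl)spirohydrindane | C[C@@]12CC[C@H](O[Si](C)(C)C(C)(C)C)[C@@](C)(CO[Si](C)(C)C(C)(C)C)[C@H]1[C@H](CO[Si](c3ccccc3)(c3ccccc3)C(C)(C)C)C1(CC=CC1)[C@H]2CC=O
F7 | step 23 | 3β,19-bis(TBS-oxy)-7-(TBDPS-oxy)-17-norgibberell-15-en-12-ol (C12 epimers) | C[C@@]12CC[C@H](O[Si](C)(C)C(C)(C)C)[C@@](C)(CO[Si](C)(C)C(C)(C)C)[C@H]1[C@H](CO[Si](c4ccccc4)(c4ccccc4)C(C)(C)C)[C@@]13C[C@@H](C(O)C[C@@H]21)C=C3
F8 | step 23 | O-[3β,19-bis(TBS-oxy)-7-(TBDPS-oxy)-17-norgibberell-15-en-12-yl] S-methyl carbonodithioate | C[C@@]12CC[C@H](O[Si](C)(C)C(C)(C)C)[C@@](C)(CO[Si](C)(C)C(C)(C)C)[C@H]1[C@H](CO[Si](c4ccccc4)(c4ccccc4)C(C)(C)C)[C@@]13C[C@@H](C(OC(=S)SC)C[C@@H]21)C=C3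
F9 | step 24 | 16-iodo-3β,19-bis(TBS-oxy)-7-(TBDPS-oxy)-17-norgibberellane (C16 epimers) | C[C@@]12CC[C@H](O[Si](C)(C)C(C)(C)C)[C@@](C)(CO[Si](C)(C)C(C)(C)C)[C@H]1[C@H](CO[Si](c4ccccc4)(c4ccccc4)C(C)(C)C)[C@@]13C[C@@H](CC[C@@H]21)C(I)C3
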